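**Retrosynthetic overview**
1. The ten-membered ring is closed last by a Ni/Cr-catalysed (Nozaki–Hiyama–Kishi) coupling C1–C10 between a (Z)-alkenyl iodide and the C1 aldehyde; this also sets C1.
2. C7–C8 comes from a Ni/Cr coupling of a 4-bromobutenolide with (Z)-3-(tributylstannyl)but-2-enal (sets C8; Sn is exchanged for I later). The C4–C5 oxirane comes from a Shi epoxidation.
3. The butenolide is made first, by a new asymmetric mono-coupling/lactonisation of a gem-dibromoacrylate linchpin (C7, C11–C13) with the enal C1–C6 (forms C6–C7, sets C6).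
4. Three 3-step fragments come from pent-4-yn-1-ol, methyl pyruvate and but-2-yn-1-ol; the tiglate comes from tigloyl chloride.
5. Ring order: butenolide, then oxirane, then ten-membered carbocycle.

Assumption: germacrane numbering (C1–C15) is used for positions; PMB = 4-methoxybenzyl. L* is a Kishi-type oxazoline–sulfonamide Cr ligand, and the enantiomer that gives the drawn configuration is fixed by a Mosher check on the first run.

Step 1
Reactants: 1 pent-4-yn-1-ol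
Product: 2 1-methoxy-4-[(pent-4-yn-1-yloxy)methyl]benzene
Conditions: NaH, PMBCl, Bu4NI (cat.), THF/DMF, 0 °C to rt
Reagents that add atoms: 4-methoxybenzyl chloride COc1ccc(CCl)cc1
Why: Williamson ether synthesis; the PMB ether survives organoaluminium, Ni/Cr and dioxirane chemistry and is removed oxidatively near the end.

Step 2
Reactants: 2 1-methoxy-4-[(pent-4-yn-1-yloxy)methyl]benzene
Product: 5 (E)-3-methyl-6-(PMB-oxy)hex-2-en-1-ol, via alkenylalane 3 (not isolated), via lithium alanate 4 (not isolated)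
Conditions: Me3Al, Cp2ZrCl2 (cat.), CH2Cl2, 0 °C to rt; then n-BuLi, THF, −78 °C; (CH2O)n, −78 °C to rt
Reagents that add atoms: trimethylaluminium C[Al](C)C; formaldehyde (from paraformaldehyde) C=O
Why: Negishi Zr-catalysed syn-carboalumination puts Me on C4 and Al on C5 on the same side, and the ate complex adds to formaldehyde with retention, so C4=C5 is formed E with C15 cis to C6.

Step 3
Reactants: 5 (E)-3-methyl-6-(PMB-oxy)hex-2-en-1-ol
Product: 6 (E)-3-methyl-6-(PMB-oxy)hex-2-enal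
Conditions: MnO2, CH2Cl2, rt
Reagents that add atoms: none
Why: MnO2 oxidises only the allylic alcohol and leaves the E geometry untouched.

Step 4
Reactants: 7 methyl pyruvate
Product: 8 methyl 3,3-dibromo-2-methylprop-2-enoate
Conditions: CBr4, PPh3, CH2Cl2, 0 °C to rt
Reagents that add atoms: carbon tetrabromide BrC(Br)(Br)Br
Why: Ramirez dibromo-olefination (Wittig reaction of Ph3P=CBr2) on the electrophilic keto group of the pyruvate.

Step 5
Reactants: 8 methyl 3,3-dibromo-2-methylprop-2-enoate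
Product: 9 methyl 3,3-dibromo-2-(bromomethyl)prop-2-enoate
Conditions: NBS, AIBN (cat.), PhCF3, reflux
Reagents that add atoms: N-bromosuccinimide O=C1CCC(=O)N1Br
Why: Wohl–Ziegler radical bromination at the only allylic C–H bonds, the 2-methyl group.

Step 6
Reactants: 9 methyl 3,3-dibromo-2-(bromomethyl)prop-2-enoate
Product: 10 methyl 2-(acetoxymethyl)-3,3-dibromoprop-2-enoate
Conditions: KOAc, DMF, rt
Reagents that add atoms: potassium acetate CC(=O)[O-].[K+]
Why: SN2 displacement of the primary allylic bromide by acetate, the vinylic C–Br bonds being inert; both bromines now sit on the future C7.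

Step 7
Reactants: 11 but-2-yn-1-ol
Product: 13 (Z)-3-iodobut-2-en-1-ol, via cyclic alkenylalanate 12 (not isolated)
Conditions: Red-Al, THF, 0 °C to rt; then I2, −78 °C
Reagents that add atoms: iodine II
Why: hydroxyl-directed trans-hydroalumination of the propargylic alcohol puts Al on C3 cis to CH2O, and iodinolysis with retention gives the Z-iodide.

Step 8
Reactants: 13 (Z)-3-iodobut-2-en-1-ol
Product: 14 (Z)-3-(tributylstannyl)but-2-en-1-ol
Conditions: (Bu3Sn)2, PdCl2(PPh3)2 (cat.), THF, 60 °C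
Reagents that add atoms: hexabutylditin CCCC[Sn](CCCC)(CCCC)[Sn](CCCC)(CCCC)CCCC
Why: Pd-catalysed stannylation of the alkenyl iodide with the distannane proceeds with retention and masks C10, so that the enal carries no halide in step 11.

Step 9
Reactants: 14 (Z)-3-(tributylstannyl)but-2-en-1-ol
Product: 15 (Z)-3-(tributylstannyl)but-2-enal
Conditions: MnO2, CH2Cl2, rt
Reagents that add atoms: none
Why: MnO2 oxidation of the allylic alcohol gives the Z-enal without isomerisation or destannylation.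

Step 10
Reactants: 6 (E)-3-methyl-6-(PMB-oxy)hex-2-enal; 10 methyl 2-(acetoxymethyl)-3,3-dibromoprop-2-enoate
Product: 18 {(5R)-4-bromo-5-[(E)-2-methyl-5-(PMB-oxy)pent-1-en-1-yl]-2-oxo-2,5-dihydrofuran-3-yl}methyl acetate, via silyl ether 16 (not isolated), via hydroxy ester 17 (not isolated)
Conditions: CrCl2 (10 mol%), L* (12 mol%), Et3N (20 mol%), NiCl2·2,9-dimethylphenanthroline (2 mol%), Mn, TMSCl, LiCl, MeCN, 0 °C to rt, 10 (1.5 equiv); then PPTS (cat.), MeOH, rt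
Reagents that add atoms: none
Why: Proposed new method: a catalytic asymmetric Ni/Cr coupling of a gem-dibromoacrylate in which only one C–Br bond reacts – Ni(0) should insert into the C–Br bond syn to the ester (carbonyl coordination, the same preference as in ester-directed Br/Mg exchange of such dibromides), the alkenyl group passes to the chiral Cr(III)–sulfonamide complex and adds to one face of the enal to set C6 (5R in 18), the silylated alkoxide lies cis to the ester and lactonises on desilylation, and the second C–Br bond survives because the mono-bromide is less reactive than the gem-dibromide and the aldehyde is the limiting partner; the closest known reactions are the catalytic asymmetric Nozaki–Hiyama–Kishi coupling of beta-haloacrylates with aldehydes to give butenolides and the stoichiometric ester-directed Br/Mg exchange of 3,3-dibromoacrylates.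

Step 11
Reactants: 18 {(5R)-4-bromo-5-[(E)-2-methyl-5-(PMB-oxy)pent-1-en-1-yl]-2-oxo-2,5-dihydrofuran-3-yl}methyl acetate; 15 (Z)-3-(tributylstannyl)but-2-enal
Product: 20 {(5R)-4-[(1S,2Z)-1-hydroxy-3-(tributylstannyl)but-2-en-1-yl]-5-[(E)-2-methyl-5-(PMB-oxy)pent-1-en-1-yl]-2-oxo-2,5-dihydrofuran-3-yl}methyl acetate, via silyl ether 19 (not isolated)
Conditions: CrCl2 (10 mol%), L* (12 mol%), Et3N, NiCl2·2,9-dimethylphenanthroline (5 mol%), Mn, TMSCl, LiCl, MeCN, rt, 15 (1.5 equiv); then PPTS (cat.), MeOH, 0 °C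
Reagents that add atoms: none
Why: catalytic asymmetric Nozaki–Hiyama–Kishi coupling in which Ni(0) inserts into the activated vinylogous acyl bromide, the alkenyl group passes to the chiral Cr(III) complex and adds 1,2 to the enal under ligand control to set C8 (1S in 20), while the alkenylstannane is inert.

Step 12
Reactants: 20 {(5R)-4-[(1S,2Z)-1-hydroxy-3-(tributylstannyl)but-2-en-1-yl]-5-[(E)-2-methyl-5-(PMB-oxy)pent-1-en-1-yl]-2-oxo-2,5-dihydrofuran-3-yl}methyl acetate; 21 tigloyl chloride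
Product: 22 (1S,2Z)-1-{(2R)-4-(acetoxymethyl)-2-[(E)-2-methyl-5-(PMB-oxy)pent-1-en-1-yl]-5-oxo-2,5-dihydrofuran-3-yl}-3-(tributylstannyl)but-2-en-1-yl (E)-2-methylbut-2-enoate
Conditions: pyridine, DMAP (cat.), CH2Cl2, 0 °C
Reagents that add atoms: none
Why: pyridine/DMAP acylation of the secondary allylic alcohol with the acid chloride, with retention at C8 and of the E-tiglate geometry.

Step 13
Reactants: 22 (1S,2Z)-1-{(2R)-4-(acetoxymethyl)-2-[(E)-2-methyl-5-(PMB-oxy)pent-1-en-1-yl]-5-oxo-2,5-dihydrofuran-3-yl}-3-(tributylstannyl)but-2-en-1-yl (E)-2-methylbut-2-enoate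
Product: 23 (1S,2Z)-1-{(2R)-4-(acetoxymethyl)-2-[(E)-2-methyl-5-(PMB-oxy)pent-1-en-1-yl]-5-oxo-2,5-dihydrofuran-3-yl}-3-iodobut-2-en-1-yl (E)-2-methylbut-2-enoate
Conditions: I2, CH2Cl2, 0 °C
Reagents that add atoms: iodine II
Why: iododestannylation is an ipso electrophilic substitution with retention and returns the Z-alkenyl iodide needed for ring closure.

Step 14
Reactants: 23 (1S,2Z)-1-{(2R)-4-(acetoxymethyl)-2-[(E)-2-methyl-5-(PMB-oxy)pent-1-en-1-yl]-5-oxo-2,5-dihydrofuran-3-yl}-3-iodobut-2-en-1-yl (E)-2-methylbut-2-enoate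
Product: 24 (1S,2Z)-1-{(2S)-4-(acetoxymethyl)-2-[(2R,3R)-3-methyl-3-[3-(PMB-oxy)propyl]oxiran-2-yl]-5-oxo-2,5-dihydrofuran-3-yl}-3-iodobut-2-en-1-yl (E)-2-methylbut-2-enoate
Conditions: D-fructose-derived Shi ketone (30 mol%), Oxone, K2CO3, Bu4NHSO4, MeCN/dimethoxymethane/aq. borate buffer (pH 10.5), 0 °C
Reagents that add atoms: potassium peroxymonosulfate (Oxone) OOS(=O)(=O)[O-].[K+]
Why: Shi asymmetric epoxidation, in which the chiral dioxirane attacks the only electron-rich alkene through a spiro transition state to give the (4R,5R)-oxirane, the butenolide, tiglate and iodoalkene being electron-poor.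

Step 15
Reactants: 24 (1S,2Z)-1-{(2S)-4-(acetoxymethyl)-2-[(2R,3R)-3-methyl-3-[3-(PMB-oxy)propyl]oxiran-2-yl]-5-oxo-2,5-dihydrofuran-3-yl}-3-iodobut-2-en-1-yl (E)-2-methylbut-2-enoate
Product: 25 (1S,2Z)-1-{(2S)-4-(acetoxymethyl)-2-[(2R,3R)-3-(3-hydroxypropyl)-3-methyloxiran-2-yl]-5-oxo-2,5-dihydrofuran-3-yl}-3-iodobut-2-en-1-yl (E)-2-methylbut-2-enoate
Conditions: DDQ, CH2Cl2/pH 7 buffer, 0 °C
Reagents that add atoms: none
Why: DDQ oxidises the electron-rich PMB ether to an oxocarbenium ion that water hydrolyses, under buffered conditions that spare the oxirane and the esters.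

Step 16
Reactants: 25 (1S,2Z)-1-{(2S)-4-(acetoxymethyl)-2-[(2R,3R)-3-(3-hydroxypropyl)-3-methyloxiran-2-yl]-5-oxo-2,5-dihydrofuran-3-yl}-3-iodobut-2-en-1-yl (E)-2-methylbut-2-enoate
Product: 26 (1S,2Z)-1-{(2S)-4-(acetoxymethyl)-2-[(2R,3R)-3-methyl-3-(3-oxopropyl)oxiran-2-yl]-5-oxo-2,5-dihydrofuran-3-yl}-3-iodobut-2-en-1-yl (E)-2-methylbut-2-enoate
Conditions: Dess–Martin periodinane, pyridine, CH2Cl2, 0 °C to rt
Reagents that add atoms: none
Why: Dess–Martin oxidation gives the aldehyde under buffered conditions without touching the oxirane or the C6 stereocentre.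

Step 17
Reactants: 26 (1S,2Z)-1-{(2S)-4-(acetoxymethyl)-2-[(2R,3R)-3-methyl-3-(3-oxopropyl)oxiran-2-yl]-5-oxo-2,5-dihydrofuran-3-yl}-3-iodobut-2-en-1-yl (E)-2-methylbut-2-enoate
Product: 28 (1S,4R,5R,6S,8S,9Z)-13-acetoxy-4,5-epoxy-1-hydroxy-8-[(E)-2-methylbut-2-enoyloxy]germacra-7(11),9-dien-12,6-olide, via silyl ether 27 (not isolated)
Conditions: CrCl2 (20 mol%), L* (25 mol%), Et3N, NiCl2·2,9-dimethylphenanthroline (5 mol%), Mn, TMSCl, LiCl, MeCN/THF, 2 mM, slow addition, rt; then PPTS (cat.), MeOH, 0 °C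
Reagents that add atoms: none
Why: intramolecular Nozaki–Hiyama–Kishi coupling (Ni inserts into C10–I, the Cr(III) alkenyl adds to the C1 aldehyde) closes the ten-membered ring with retention of the Z-alkene, and the chiral sulfonamide ligand directs attack to the aldehyde face that gives 1S.

**Compound list**
1 | pent-4-yn-1-ol | C#CCCCO | starting material
2 | 1-methoxy-4-[(pent-4-yn-1-yloxy)methyl]benzene | C#CCCCOCc1ccc(OC)cc1 | intermediate
3 | dimethyl[(E)-2-methyl-5-(PMB-oxy)pent-1-en-1-yl]alane | COc1ccc(COCCC/C(C)=C/[Al](C)C)cc1 | intermediate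
4 | lithium butyl(dimethyl)[(E)-2-methyl-5-(PMB-oxy)pent-1-en-1-yl]aluminate | [Li+].CCCC[Al-](C)(C)/C=C(\C)CCCOCc1ccc(OC)cc1 | intermediate
5 | (E)-3-methyl-6-(PMB-oxy)hex-2-en-1-ol | COc1ccc(COCCC/C(C)=C/CO)cc1 | intermediate
6 | (E)-3-methyl-6-(PMB-oxy)hex-2-enal | COc1ccc(COCCC/C(C)=C/C=O)cc1 | intermediate
7 | methyl pyruvate | COC(=O)C(C)=O | starting material
8 | methyl 3,3-dibromo-2-methylprop-2-enoate | COC(=O)C(C)=C(Br)Br | intermediate
9 | methyl 3,3-dibromo-2-(bromomethyl)prop-2-enoate | COC(=O)C(CBr)=C(Br)Br | intermediate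
10 | methyl 2-(acetoxymethyl)-3,3-dibromoprop-2-enoate | COC(=O)C(COC(C)=O)=C(Br)Br | intermediate
11 | but-2-yn-1-ol | CC#CCO | starting material
12 | sodium 2,2-bis(2-methoxyethoxy)-3-methyl-2,5-dihydro-1,2-oxaluminol-2-uide (cyclic Z-alkenylalanate) | [Na+].CC1=CCO[Al-]1(OCCOC)OCCOC | intermediate
13 | (Z)-3-iodobut-2-en-1-ol | C/C(I)=C/CO | intermediate
14 | (Z)-3-(tributylstannyl)but-2-en-1-ol | CCCC[Sn](CCCC)(CCCC)/C(C)=C\CO | intermediate
15 | (Z)-3-(tributylstannyl)but-2-enal | CCCC[Sn](CCCC)(CCCC)/C(C)=C\C=O | intermediate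
16 | methyl (2E,4R,5E)-2-(acetoxymethyl)-3-bromo-6-methyl-9-(PMB-oxy)-4-(trimethylsilyloxy)nona-2,5-dienoate | COC(=O)/C(COC(C)=O)=C(/Br)[C@H](O[Si](C)(C)C)/C=C(\C)CCCOCc1ccc(OC)cc1 | intermediate
17 | methyl (2E,4R,5E)-2-(acetoxymethyl)-3-bromo-4-hydroxy-6-methyl-9-(PMB-oxy)nona-2,5-dienoate | COC(=O)/C(COC(C)=O)=C(/Br)[C@H](O)/C=C(\C)CCCOCc1ccc(OC)cc1 | intermediate
18 | {(5R)-4-bromo-5-[(E)-2-methyl-5-(PMB-oxy)pent-1-en-1-yl]-2-oxo-2,5-dihydrofuran-3-yl}methyl acetate | COc1ccc(COCCC/C(C)=C/[C@H]2OC(=O)C(COC(C)=O)=C2Br)cc1 | intermediate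
19 | {(5R)-5-[(E)-2-methyl-5-(PMB-oxy)pent-1-en-1-yl]-2-oxo-4-[(1S,2Z)-3-(tributylstannyl)-1-(trimethylsilyloxy)but-2-en-1-yl]-2,5-dihydrofuran-3-yl}methyl acetate | COc1ccc(COCCC/C(C)=C/[C@H]2OC(=O)C(COC(C)=O)=C2[C@@H](O[Si](C)(C)C)/C=C(/C)[Sn](CCCC)(CCCC)CCCC)cc1 | intermediate
20 | {(5R)-4-[(1S,2Z)-1-hydroxy-3-(tributylstannyl)but-2-en-1-yl]-5-[(E)-2-methyl-5-(PMB-oxy)pent-1-en-1-yl]-2-oxo-2,5-dihydrofuran-3-yl}methyl acetate | COc1ccc(COCCC/C(C)=C/[C@H]2OC(=O)C(COC(C)=O)=C2[C@@H](O)/C=C(/C)[Sn](CCCC)(CCCC)CCCC)cc1 | intermediate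
21 | tigloyl chloride, (E)-2-methylbut-2-enoyl chloride | C/C=C(\C)C(=O)Cl | starting material
22 | (1S,2Z)-1-{(2R)-4-(acetoxymethyl)-2-[(E)-2-methyl-5-(PMB-oxy)pent-1-en-1-yl]-5-oxo-2,5-dihydrofuran-3-yl}-3-(tributylstannyl)but-2-en-1-yl (E)-2-methylbut-2-enoate | COc1ccc(COCCC/C(C)=C/[C@H]2OC(=O)C(COC(C)=O)=C2[C@@H](OC(=O)/C(C)=C/C)/C=C(/C)[Sn](CCCC)(CCCC)CCCC)cc1 | intermediate
23 | (1S,2Z)-1-{(2R)-4-(acetoxymethyl)-2-[(E)-2-methyl-5-(PMB-oxy)pent-1-en-1-yl]-5-oxo-2,5-dihydrofuran-3-yl}-3-iodobut-2-en-1-yl (E)-2-methylbut-2-enoate | COc1ccc(COCCC/C(C)=C/[C@H]2OC(=O)C(COC(C)=O)=C2[C@@H](OC(=O)/C(C)=C/C)/C=C(/C)I)cc1 | intermediate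
24 | (1S,2Z)-1-{(2S)-4-(acetoxymethyl)-2-[(2R,3R)-3-methyl-3-[3-(PMB-oxy)propyl]oxiran-2-yl]-5-oxo-2,5-dihydrofuran-3-yl}-3-iodobut-2-en-1-yl (E)-2-methylbut-2-enoate | COc1ccc(COCCC[C@@]2(C)O[C@@H]2[C@H]2OC(=O)C(COC(C)=O)=C2[C@@H](OC(=O)/C(C)=C/C)/C=C(/C)I)cc1 | intermediate
25 | (1S,2Z)-1-{(2S)-4-(acetoxymethyl)-2-[(2R,3R)-3-(3-hydroxypropyl)-3-methyloxiran-2-yl]-5-oxo-2,5-dihydrofuran-3-yl}-3-iodobut-2-en-1-yl (E)-2-methylbut-2-enoate | OCCC[C@@]1(C)O[C@@H]1[C@H]1OC(=O)C(COC(C)=O)=C1[C@@H](OC(=O)/C(C)=C/C)/C=C(/C)I | intermediate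
26 | (1S,2Z)-1-{(2S)-4-(acetoxymethyl)-2-[(2R,3R)-3-methyl-3-(3-oxopropyl)oxiran-2-yl]-5-oxo-2,5-dihydrofuran-3-yl}-3-iodobut-2-en-1-yl (E)-2-methylbut-2-enoate | O=CCC[C@@]1(C)O[C@@H]1[C@H]1OC(=O)C(COC(C)=O)=C1[C@@H](OC(=O)/C(C)=C/C)/C=C(/C)I | intermediate
27 | 1-O-trimethylsilyl ether of 28 | C/C=C(\C)C(=O)O[C@H]1/C=C(/C)[C@@H](O[Si](C)(C)C)CC[C@@]2(C)O[C@@H]2[C@H]2OC(=O)C(COC(C)=O)=C12 | intermediate
28 | (1S,4R,5R,6S,8S,9Z)-13-acetoxy-4,5-epoxy-1-hydroxy-8-[(E)-2-methylbut-2-enoyloxy]germacra-7(11),9-dien-12,6-olide (CNP0222387.1) | C/C=C(\C)C(=O)O[C@H]1/C=C(/C)[C@@H](O)CC[C@@]2(C)O[C@@H]2[C@H]2OC(=O)C(COC(C)=O)=C12 | target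

**Step count and risks**
Total step count: 17. Longest linear sequence: 11 (steps 1–3 and 10–17).

Step 10, the new coupling, may give double coupling, insertion into the wrong C–Br bond or low ee. The fallback uses known reactions only, sets out from 6 and 10 and comes back at 18. Pinnick oxidation of 6 (NaClO2, NaH2PO4, 2-methylbut-2-ene) gives (E)-3-methyl-6-(PMB-oxy)hex-2-enoic acid F1. 1-Chloro-N,N,2-trimethylprop-1-en-1-amine (Ghosez reagent) turns it into (E)-3-methyl-6-(PMB-oxy)hex-2-enoyl chloride F2. Ester-directed Br/Mg exchange of 10 (i-PrMgCl, THF, −78 °C) gives the carbenoid [(E)-2-(acetoxymethyl)-1-bromo-3-methoxy-3-oxoprop-1-en-1-yl]magnesium chloride F3. F3 is acylated by F2 at −78 °C to methyl (2E,5E)-2-(acetoxymethyl)-3-bromo-6-methyl-4-oxo-9-(PMB-oxy)nona-2,5-dienoate F4. Corey–Bakshi–Shibata reduction with (S)-Me-CBS/catecholborane (bromoalkenyl group as the large substituent) gives hydroxy ester 17, which lactonises with PPTS to 18.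

Step 11 may fail because the chromium alkenyl of the bromobutenolide can open by loss of the lactone carboxylate, and because C8 rests on ligand control alone. The fallback sets out from 18 (with 15) and comes back at 20. Classical stoichiometric CrCl2 with catalytic NiCl2 in DMSO, without ligand, gives 20 mixed with its C8 epimer, {(5R)-4-[(1R,2Z)-1-hydroxy-3-(tributylstannyl)but-2-en-1-yl]-5-[(E)-2-methyl-5-(PMB-oxy)pent-1-en-1-yl]-2-oxo-2,5-dihydrofuran-3-yl}methyl acetate F5. Dess–Martin oxidation of the mixture gives the cross-conjugated ketone {(5R)-5-[(E)-2-methyl-5-(PMB-oxy)pent-1-en-1-yl]-2-oxo-4-[(Z)-3-(tributylstannyl)but-2-enoyl]-2,5-dihydrofuran-3-yl}methyl acetate F6. (R)-Me-CBS/catecholborane at −78 °C reduces F6 to 20, so C8 is set by reagent-controlled reduction instead of by the coupling.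

Step 17 may fail through strain in the oxirane-bearing ten-membered ring, oligomer formation or poor C1 selectivity. The fallback sets out from 23 and comes back at 28; it closes the ring on the more flexible 4,5-alkene and moves the epoxidation to the end. DDQ on 23 gives (1S,2Z)-1-{(2R)-4-(acetoxymethyl)-2-[(E)-5-hydroxy-2-methylpent-1-en-1-yl]-5-oxo-2,5-dihydrofuran-3-yl}-3-iodobut-2-en-1-yl (E)-2-methylbut-2-enoate F7. Dess–Martin oxidation gives the aldehyde (1S,2Z)-1-{(2R)-4-(acetoxymethyl)-2-[(E)-2-methyl-5-oxopent-1-en-1-yl]-5-oxo-2,5-dihydrofuran-3-yl}-3-iodobut-2-en-1-yl (E)-2-methylbut-2-enoate F8. Ni/Cr ring closure under the step 17 conditions gives, through the 1-O-trimethylsilyl ether of the macrocycle F9, (1S,6R,8S)-13-acetoxy-1-hydroxy-8-(tigloyloxy)germacra-4E,7(11),9Z-trien-12,6-olide F10. The Shi epoxidation of step 14 is then run on F10, where the 4,5-alkene is the only electron-rich alkene and no iodide is present, to give 28.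

**Further compounds**
F1 | step 10 | (E)-3-methyl-6-(PMB-oxy)hex-2-enoic acid | COc1ccc(COCCC/C(C)=C/C(=O)O)cc1
F2 | step 10 | (E)-3-methyl-6-(PMB-oxy)hex-2-enoyl chloride | COc1ccc(COCCC/C(C)=C/C(=O)Cl)cc1
F3 | step 10 | [(E)-2-(acetoxymethyl)-1-bromo-3-methoxy-3-oxoprop-1-en-1-yl]magnesium chloride | COC(=O)/C(COC(C)=O)=C(/Br)[Mg]Cl
F4 | step 10 | methyl (2E,5E)-2-(acetoxymethyl)-3-bromo-6-methyl-4-oxo-9-(PMB-oxy)nona-2,5-dienoate | COC(=O)/C(COC(C)=O)=C(/Br)C(=O)/C=C(\C)CCCOCc1ccc(OC)cc1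
F5 | step 11 | {(5R)-4-[(1R,2Z)-1-hydroxy-3-(tributylstannyl)but-2-en-1-yl]-5-[(E)-2-methyl-5-(PMB-oxy)pent-1-en-1-yl]-2-oxo-2,5-dihydrofuran-3-yl}methyl acetate | COc1ccc(COCCC/C(C)=C/[C@H]2OC(=O)C(COC(C)=O)=C2[C@H](O)/C=C(/C)[Sn](CCCC)(CCCC)CCCC)cc1
F6 | step 11 | {(5R)-5-[(E)-2-methyl-5-(PMB-oxy)pent-1-en-1-yl]-2-oxo-4-[(Z)-3-(tributylstannyl)but-2-enoyl]-2,5-dihydrofuran-3-yl}methyl acetate | COc1ccc(COCCC/C(C)=C/[C@H]2OC(=O)C(COC(C)=O)=C2C(=O)/C=C(/C)[Sn](CCCC)(CCCC)CCCC)cc1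
F7 | step 17 | (1S,2Z)-1-{(2R)-4-(acetoxymethyl)-2-[(E)-5-hydroxy-2-methylpent-1-en-1-yl]-5-oxo-2,5-dihydrofuran-3-yl}-3-iodobut-2-en-1-yl (E)-2-methylbut-2-enoate | OCCC/C(C)=C/[C@H]1OC(=O)C(COC(C)=O)=C1[C@@H](OC(=O)/C(C)=C/C)/C=C(/C)I
F8 | step 17 | (1S,2Z)-1-{(2R)-4-(acetoxymethyl)-2-[(E)-2-methyl-5-oxopent-1-en-1-yl]-5-oxo-2,5-dihydrofuran-3-yl}-3-iodobut-2-en-1-yl (E)-2-methylbut-2-enoate | O=CCC/C(C)=C/[C@H]1OC(=O)C(COC(C)=O)=C1[C@@H](OC(=O)/C(C)=C/C)/C=C(/C)I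
F9 | step 17 | 1-O-trimethylsilyl ether of F10 | C/C=C(\C)C(=O)O[C@H]1/C=C(/C)[C@@H](O[Si](C)(C)C)CC/C(C)=C/[C@H]2OC(=O)C(COC(C)=O)=C12
F10 | step 17 | (1S,6R,8S)-13-acetoxy-1-hydroxy-8-(tigloyloxy)germacra-4E,7(11),9Z-trien-12,6-olide | C/C=C(\C)C(=O)O[C@H]1/C=C(/C)[C@@H](O)CC/C(C)=C/[C@H]2OC(=O)C(COC(C)=O)=C12
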